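The cembrane numbering is used: C1 carries the isopropenyl group, C2 is the CH2 on furan carbon C3, C18 is the furan ester, C20 the ester on C12. The 14-membered carbocycle (counted through furan C3–C6) is closed at C1–C2 by an enantioselective Ireland–Claisen ring contraction. Its precursor is a 17-membered furanophane lactone in which C2 bears an extra carboxyl, esterified with the E-allylic alcohol O–C16H2–C15(Me)=C1. One [3,3] shift forms C1–C2, sets C1 and unveils the isopropenyl group. It exploits the acidity of C2–H (furfurylic, vinylogous to the C18 ester) and the allylic position of C1. The tethering carboxyl is then excised by radical decarboxylation.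

Key step: step 13

Remark on the chemistry: (R)-(−)-linalool of high enantiomeric purity is taken as commercially available.
Remark on the chemistry: the facial sense of the diazaborolidine controller on this E-allyl furylacetate is assumed to follow the chair model of simple E-allyl esters; the enantiomer to be used is the one that delivers C1 (R).

Step 1
Reactants: 1 (R)-linalool
Product: 2 (3R)-3,7-dimethyl-3-(triethylsilyloxy)octa-1,6-diene
Conditions: TESOTf, 2,6-lutidine, CH2Cl2, −78 → 0 °C
Reagents that add atoms: triethylsilyl trifluoromethanesulfonate, CC[Si](CC)(CC)OS(=O)(=O)C(F)(F)F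
Why: Silyl triflate silylation of the tertiary alcohol should be clean and prevents lactol formation from the aldehyde made next; the C8 stereocentre comes unchanged from the chiral pool.

Step 2
Reactants: 2 (3R)-3,7-dimethyl-3-(triethylsilyloxy)octa-1,6-diene
Product: 3 (4R)-4-methyl-4-(triethylsilyloxy)hex-5-enal
Conditions: O3 (1.0 equiv), pyridine, CH2Cl2, −78 °C; then PPh3
Reagents that add atoms: ozone, [O-][O+]=O
Why: Chemoselective ozonolysis should cleave only the electron-rich trisubstituted alkene and leave the hindered monosubstituted vinyl group.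

Step 3
Reactants: 3 (4R)-4-methyl-4-(triethylsilyloxy)hex-5-enal; 4 dimethyl 3-oxopentanedioate
Product: 6 methyl 2-(2-methoxy-2-oxoethyl)-5-[(2R)-2-methyl-2-(triethylsilyloxy)but-3-en-1-yl]furan-3-carboxylate, via alpha-chloroaldehyde 5 (not isolated)
Conditions: NCS, L-proline (10 mol%), CH2Cl2, 0 °C → rt; then 4, pyridine, 50 °C
Reagents that add atoms: none
Why: Enamine-catalysed alpha-chlorination followed by a Feist–Benary furan synthesis (aldol at the aldehyde, 5-exo O-alkylation with loss of chloride, dehydration) should give the furan with the ester on C4, the CH2CO2Me arm on C3 and the side chain on C6.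

Step 4
Reactants: 6 methyl 2-(2-methoxy-2-oxoethyl)-5-[(2R)-2-methyl-2-(triethylsilyloxy)but-3-en-1-yl]furan-3-carboxylate
Product: 7 methyl 2-(2-methoxy-2-oxoethyl)-5-[(2S)-2-methyl-5-oxo-2-(triethylsilyloxy)pentyl]furan-3-carboxylate
Conditions: Rh(acac)(CO)2 (1 mol%), Xantphos (2 mol%), CO/H2 (1:1, 20 bar), toluene, 80 °C
Reagents that add atoms: carbon monoxide, [C-]#[O+]
Why: Hydroformylation of a vinyl group that has a quaternary neighbour and no allylic hydrogen should be fully linear-selective and adds C11 as the aldehyde.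

Step 5
Reactants: 7 methyl 2-(2-methoxy-2-oxoethyl)-5-[(2S)-2-methyl-5-oxo-2-(triethylsilyloxy)pentyl]furan-3-carboxylate
Product: 9 methyl 5-[(2R)-3-(2-formyl-1,3-dithian-2-yl)-2-methyl-2-(triethylsilyloxy)propyl]-2-(2-methoxy-2-oxoethyl)furan-3-carboxylate, via pyrrolidine enamine 8 (not isolated)
Conditions: pyrrolidine, 4 Å molecular sieves, CH2Cl2, rt; then TsS(CH2)3STs, Et3N, MeCN, 60 °C; aq. NaOAc/AcOH
Reagents that add atoms: S,S'-propane-1,3-diyl bis(4-methylbenzenethiosulfonate), Cc1ccc(cc1)S(=O)(=O)SCCCSS(=O)(=O)c1ccc(C)cc1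
Why: Dithiane transfer (double alpha-sulfenylation of the enamine by trimethylene dithiotosylate) should mask the future C10 ketone as a 1,3-dithiane next to a non-enolisable aldehyde, without any organolithium reagent that would attack the esters.

Step 6
Reactants: 10 (R)-4-benzyl-1,3-oxazolidin-2-one; 11 hex-5-enoyl chloride
Product: 12 (R)-4-benzyl-3-(hex-5-enoyl)-1,3-oxazolidin-2-one
Conditions: n-BuLi, THF, −78 °C; then 11
Reagents that add atoms: none
Why: N-Acylation of the lithiated oxazolidinone is a standard and reliable reaction.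

Step 7
Reactants: 12 (R)-4-benzyl-3-(hex-5-enoyl)-1,3-oxazolidin-2-one; 13 methacrolein
Product: 14 (R)-4-benzyl-3-[(E)-6-methyl-7-oxohept-5-enoyl]-1,3-oxazolidin-2-one
Conditions: second-generation Hoveyda–Grubbs catalyst RuCl2(H2IMes)(=CH-C6H4-2-OiPr) (5 mol%), 13 (5 equiv), CH2Cl2, 40 °C
Reagents that add atoms: none
Why: Olefin cross-metathesis with excess methacrolein should give the trisubstituted enal with high E selectivity under thermodynamic control.

Step 8
Reactants: 14 (R)-4-benzyl-3-[(E)-6-methyl-7-oxohept-5-enoyl]-1,3-oxazolidin-2-one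
Product: 15 (R)-4-benzyl-3-[(E)-7-hydroxy-6-methylhept-5-enoyl]-1,3-oxazolidin-2-one
Conditions: NaBH4, CeCl3·7H2O, MeOH, −40 °C
Reagents that add atoms: none
Why: Luche 1,2-reduction should convert the enal into the E-allylic alcohol (C16–OH) without touching the imide.

Step 9
Reactants: 15 (R)-4-benzyl-3-[(E)-7-hydroxy-6-methylhept-5-enoyl]-1,3-oxazolidin-2-one; 9 the formyl dithiane
Product: 17 anti-aldol imide with free C11 and C16 hydroxyls, via bis-trimethylsilyl ether 16 (not isolated)
Conditions: MgCl2 (30 mol%), Et3N, TMSCl, EtOAc, rt; then CF3CO2H (cat.), MeOH, rt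
Reagents that add atoms: none
Why: The magnesium-halide-catalysed direct anti-aldol of an N-acyloxazolidinone with a non-enolisable aldehyde (soft enolisation, chelated Z-enolate, attack on the face opposite the benzyl group, boat transition state, turnover by silylation) should set C12 (S) and C11 (R) in the anti relationship; the allylic hydroxyl is silylated in the flask and released in the work-up.

Step 10
Reactants: 17 anti-aldol imide
Product: 18 seco triester diol (C20 methyl ester)
Conditions: MeMgBr, MeOH, CH2Cl2, 0 °C (MeOMgBr formed in the flask)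
Reagents that add atoms: bromomagnesium methoxide, C[O-].[Mg+2].[Br-]
Why: Chelation-assisted methanolysis of the exocyclic imide carbonyl should release the C20 methyl ester without retro-aldol or epimerisation at C12.

Step 11
Reactants: 18 seco triester diol
Product: 19 seco acid (free CH2CO2H on furan C3)
Conditions: Me3SnOH, 1,2-dichloroethane, 70 °C; dilute aq. HCl wash
Reagents that add atoms: trimethyltin hydroxide, C[Sn](C)(C)O
Why: Mild tin hydroxide hydrolysis should cleave only the unhindered primary CH2CO2Me ester and leave the alpha-branched C20 ester and the conjugated C18 furan ester.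

Step 12
Reactants: 19 seco acid
Product: 21 17-membered furanophane lactone (allyl furylacetate), via mixed anhydride 20 (not isolated)
Conditions: 2-methyl-6-nitrobenzoic anhydride, DMAP, CH2Cl2, rt, slow addition (final 1 mM)
Reagents that add atoms: none
Why: Shiina macrolactonisation should acylate the unhindered primary allylic C16 hydroxyl in preference to the C11 hydroxyl, which is flanked by two branched carbons.

Step 13
Reactants: 21 17-membered furanophane lactone
Product: 25 ring-contracted acid with a carboxyl on C2, via silyl ether 22 (not isolated), via boron ketene acetal 23 (not isolated), via acyloxyborane 24 (not isolated)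
Conditions: N,O-bis(trimethylsilyl)acetamide, CH2Cl2, rt, then evaporation; trans-2-bromo-1,3-bis{[3,5-bis(trifluoromethyl)phenyl]sulfonyl}-4,5-diphenyl-1,3,2-diazaborolidine (1.5–2 equiv, enantiomer giving the drawn C1 configuration), Et3N, toluene/CH2Cl2, −78 → 4 °C; aq. work-up, then HF·pyridine, THF, 0 °C
Reagents that add atoms: none
Why: The controller-bound lactone is deprotonated by Et3N at C2 (the only alpha carbon that is both furfurylic and vinylogous to the C18 ester), and the O-boron ketene acetal undergoes a concerted suprafacial [3,3] shift through the chair array C2=C(OB)–O–C16–C15=C1, forming C1–C2 while O–C16 breaks and C15=C16 becomes the isopropenyl alkene. The closest known reaction type is the enantioselective boron-enolate Ireland–Claisen ring contraction of macrolactones to carbocycles. The 14-membered carbocycle is closed by ring contraction, a transannular sigmatropic shift inside the 17-membered lactone and not an exo or endo cyclisation of an open chain. C1 is set by reagent control: the twofold-symmetric diazaborolidine shields one face of the ketene acetal and the chair places C14 equatorial on the E-alkene, which fixes the face of C1 whatever the enolate geometry, while the C2 stereocentre is erased in step 14. The step needs site-selective enolisation (secured by the far higher acidity of C2–H over C12–H), exclusive bonding at C1 and not C16 (guaranteed by the sigmatropic mechanism) and facial selectivity at C1 (controller plus E geometry of C1=C15). The HF work-up also removes both silyl ethers.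

Step 14
Reactants: 25 ring-contracted acid
Product: 27 dithiane-protected macrocycle, via Barton ester 26 (not isolated)
Conditions: N-hydroxypyridine-2-thione, N,N'-dicyclohexylcarbodiimide, DMAP (cat.), CH2Cl2, dark, rt; then t-BuSH, visible light, rt
Reagents that add atoms: none
Why: Barton reductive decarboxylation (radical chain; the furfuryl radical at C2 abstracts hydrogen from the thiol) should turn C2 into the required CH2 without affecting C1, the dithiane or the alkene.

Step 15
Reactants: 27 dithiane-protected macrocycle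
Product: 28 CNP0218204.1
Conditions: MeI, CaCO3, MeCN/H2O (4:1), 40 °C
Reagents that add atoms: water, O
Why: Alkylative hydrolysis of the dithiane should unveil the C10 ketone under near-neutral conditions that spare the hydroxy ketone array, the furan and the isopropenyl group.

Compound list
1 | (R)-linalool, (3R)-3,7-dimethylocta-1,6-dien-3-ol | C=C[C@](C)(O)CCC=C(C)C | starting material
2 | (3R)-3,7-dimethyl-3-(triethylsilyloxy)octa-1,6-diene | C=C[C@](C)(O[Si](CC)(CC)CC)CCC=C(C)C | intermediate
3 | (4R)-4-methyl-4-(triethylsilyloxy)hex-5-enal | C=C[C@](C)(O[Si](CC)(CC)CC)CCC=O | intermediate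
4 | dimethyl 3-oxopentanedioate | COC(=O)CC(=O)CC(=O)OC | starting material
5 | (4R)-2-chloro-4-methyl-4-(triethylsilyloxy)hex-5-enal, both C2 epimers | C=C[C@](C)(O[Si](CC)(CC)CC)CC(Cl)C=O | intermediate
6 | methyl 2-(2-methoxy-2-oxoethyl)-5-[(2R)-2-methyl-2-(triethylsilyloxy)but-3-en-1-yl]furan-3-carboxylate | C=C[C@](C)(O[Si](CC)(CC)CC)Cc1cc(C(=O)OC)c(CC(=O)OC)o1 | intermediate
7 | methyl 2-(2-methoxy-2-oxoethyl)-5-[(2S)-2-methyl-5-oxo-2-(triethylsilyloxy)pentyl]furan-3-carboxylate | O=CCC[C@](C)(O[Si](CC)(CC)CC)Cc1cc(C(=O)OC)c(CC(=O)OC)o1 | intermediate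
8 | E-pyrrolidine enamine of aldehyde 7 | N1(CCCC1)/C=C/C[C@](C)(O[Si](CC)(CC)CC)Cc1cc(C(=O)OC)c(CC(=O)OC)o1 | intermediate
9 | methyl 5-[(2R)-3-(2-formyl-1,3-dithian-2-yl)-2-methyl-2-(triethylsilyloxy)propyl]-2-(2-methoxy-2-oxoethyl)furan-3-carboxylate | O=CC1(SCCCS1)C[C@](C)(O[Si](CC)(CC)CC)Cc1cc(C(=O)OC)c(CC(=O)OC)o1 | intermediate
10 | (R)-4-benzyl-1,3-oxazolidin-2-one | O=C1N[C@H](Cc2ccccc2)CO1 | starting material
11 | hex-5-enoyl chloride | C=CCCCC(Cl)=O | starting material
12 | (R)-4-benzyl-3-(hex-5-enoyl)-1,3-oxazolidin-2-one | C=CCCCC(=O)N1[C@H](Cc2ccccc2)COC1=O | intermediate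
13 | methacrolein, 2-methylprop-2-enal | C=C(C)C=O | starting material
14 | (R)-4-benzyl-3-[(E)-6-methyl-7-oxohept-5-enoyl]-1,3-oxazolidin-2-one | O=C/C(C)=C/CCCC(=O)N1[C@H](Cc2ccccc2)COC1=O | intermediate
15 | (R)-4-benzyl-3-[(E)-7-hydroxy-6-methylhept-5-enoyl]-1,3-oxazolidin-2-one | OC/C(C)=C/CCCC(=O)N1[C@H](Cc2ccccc2)COC1=O | intermediate
16 | bis-trimethylsilyl ether (C11–O and C16–O) of aldol imide 17 | C[Si](C)(C)OC/C(C)=C/CC[C@H](C(=O)N1[C@H](Cc2ccccc2)COC1=O)[C@@H](O[Si](C)(C)C)C1(SCCCS1)C[C@](C)(O[Si](CC)(CC)CC)Cc1cc(C(=O)OC)c(CC(=O)OC)o1 | intermediate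
17 | anti-aldol imide: C12 (S), C11 (R) hydroxyl, C10 as 1,3-dithiane, C8 triethylsilyl ether, E-allylic alcohol terminus, furan diester | OC/C(C)=C/CC[C@H](C(=O)N1[C@H](Cc2ccccc2)COC1=O)[C@@H](O)C1(SCCCS1)C[C@](C)(O[Si](CC)(CC)CC)Cc1cc(C(=O)OC)c(CC(=O)OC)o1 | intermediate
18 | seco triester diol: as 17 with the imide replaced by the C20 methyl ester | OC/C(C)=C/CC[C@H](C(=O)OC)[C@@H](O)C1(SCCCS1)C[C@](C)(O[Si](CC)(CC)CC)Cc1cc(C(=O)OC)c(CC(=O)OC)o1 | intermediate
19 | seco acid: as 18 with the furan C3 arm as CH2CO2H | OC/C(C)=C/CC[C@H](C(=O)OC)[C@@H](O)C1(SCCCS1)C[C@](C)(O[Si](CC)(CC)CC)Cc1cc(C(=O)OC)c(CC(=O)O)o1 | intermediate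
20 | mixed anhydride of 19 with 2-methyl-6-nitrobenzoic acid | OC/C(C)=C/CC[C@H](C(=O)OC)[C@@H](O)C1(SCCCS1)C[C@](C)(O[Si](CC)(CC)CC)Cc1cc(C(=O)OC)c(CC(=O)OC(=O)c2c(C)cccc2[N+](=O)[O-])o1 | intermediate
21 | 17-membered furanophane lactone: C2 carboxyl esterified with the C16 oxygen, E-C1=C15 | O1C/C(C)=C/CC[C@H](C(=O)OC)[C@@H](O)C2(SCCCS2)C[C@](C)(O[Si](CC)(CC)CC)Cc2cc(C(=O)OC)c(CC1=O)o2 | intermediate
22 | C11 trimethylsilyl ether of lactone 21 | O1C/C(C)=C/CC[C@H](C(=O)OC)[C@@H](O[Si](C)(C)C)C2(SCCCS2)C[C@](C)(O[Si](CC)(CC)CC)Cc2cc(C(=O)OC)c(CC1=O)o2 | intermediate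
23 | O-boron ketene acetal of 22 carrying the trans-diazaborolidine (controller configuration not encoded in the SMILES of 23 and 24), enolate geometry not defined | O1C/C(C)=C/CC[C@H](C(=O)OC)[C@@H](O[Si](C)(C)C)C2(SCCCS2)C[C@](C)(O[Si](CC)(CC)CC)Cc2cc(C(=O)OC)c(C=C1OB1N(S(=O)(=O)c3cc(cc(c3)C(F)(F)F)C(F)(F)F)C(c3ccccc3)C(c3ccccc3)N1S(=O)(=O)c1cc(cc(c1)C(F)(F)F)C(F)(F)F)o2 | intermediate
24 | ring-contracted acyloxyborane: C1 (R) with isopropenyl, C2 carboxyl bound to boron, both silyl ethers in place | C=C(C)[C@@H]1CC[C@H](C(=O)OC)[C@@H](O[Si](C)(C)C)C3(SCCCS3)C[C@](C)(O[Si](CC)(CC)CC)CC2=CC(C(=O)OC)=C(C1C(=O)OB1N(S(=O)(=O)c3cc(cc(c3)C(F)(F)F)C(F)(F)F)C(c3ccccc3)C(c3ccccc3)N1S(=O)(=O)c1cc(cc(c1)C(F)(F)F)C(F)(F)F)O2 | intermediate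
25 | ring-contracted acid: 2-carboxy derivative of 27, C2 configuration not defined | C=C(C)[C@@H]1CC[C@H](C(=O)OC)[C@@H](O)C3(SCCCS3)C[C@](C)(O)CC2=CC(C(=O)OC)=C(C1C(=O)O)O2 | intermediate
26 | Barton ester (N-acyloxypyridine-2-thione) of acid 25 | C=C(C)[C@@H]1CC[C@H](C(=O)OC)[C@@H](O)C3(SCCCS3)C[C@](C)(O)CC2=CC(C(=O)OC)=C(C1C(=O)ON1C=CC=CC1=S)O2 | intermediate
27 | dithiane-protected macrocycle: the target with C10 as its 1,3-dithiane | C=C(C)[C@@H]1CC[C@H](C(=O)OC)[C@@H](O)C3(SCCCS3)C[C@](C)(O)CC2=CC(C(=O)OC)=C(C1)O2 | intermediate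
28 | CNP0218204.1 (1R,8R,11R,12S in the numbering used here) | C=C(C)[C@@H]1CC[C@H](C(=O)OC)[C@@H](O)C(=O)C[C@](C)(O)CC2=CC(C(=O)OC)=C(C1)O2 | target

Total step count: 15. Longest linear sequence: 12 steps (steps 1–5 and 9–15, from (R)-linalool); the oxazolidinone branch is steps 6–8.

Steps most likely to fail

Step 13. The risks are insufficient facial discrimination at C1 in a mismatched controller–substrate pairing, a competing boat transition state, and sequestration of the boron reagent by the dithiane sulfur atoms and ester carbonyls so that enolisation stalls. The fallback closes the same C1–C2 bond by an intramolecular Nozaki–Hiyama–Kishi allylation and sets out from aldehyde 3. Chlorination to 5 as in step 3, then Feist–Benary condensation with methyl 4,4-dimethoxy-3-oxobutanoate in pyridine, would give the furan acetal F1. Hydroformylation as in step 4 gives the aldehyde F2, and dithiane transfer as in step 5 gives the formyl dithiane F3. The anti-aldol of step 9 with 15 gives the imide F4, and MeOMgBr gives the methyl ester F5. Aqueous HCl in THF unmasks the furfural and removes the silyl ether to give the triol aldehyde F6. MsCl/Et3N then LiBr converts the primary allylic alcohol into the allylic bromide F7. CrCl2 with catalytic NiCl2 in THF at high dilution closes the ring to the homoallylic alcohol F8; the allylchromium adds anti-selectively at its gamma carbon C1, and a chiral sulfonamide ligand can be added for reagent control. 1,1'-Thiocarbonyldiimidazole acylates the less hindered furfuryl hydroxyl to give the thiocarbonylimidazolide F9. Bu3SnH/AIBN in toluene then removes the C2 oxygen, and the sequence returns to the route at 27.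

Step 9. The risks are slow addition to the hindered alpha,alpha-dithio aldehyde under soft enolisation, competing enolisation of the furylacetate arm, and erosion of anti selectivity. The fallback replaces the catalytic direct aldol by a stoichiometric preformed enolate reacting through an open transition state. From 15, Bu2BOTf (2.2 equiv, the second equivalent masking the allylic hydroxyl as its borinate) and iPr2NEt in CH2Cl2 at −78 °C give the Z-boron enolate. This is added to 9 precomplexed with Et2AlCl, which should give the same anti adduct through the same enolate face. A non-oxidative work-up protects the dithiane, and the sequence returns at 17 without any new compound.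

Step 11. The risks are loss of site selectivity among the three methyl esters, and beta-elimination or retro-aldol of the beta-hydroxy ester on prolonged heating. The fallback moves the differentiation to a stage with only two esters and sets out from 9. LiOH (1.0 equiv) in THF/H2O at 0 °C should hydrolyse only the aliphatic ester to give the formyl dithiane acid F10. The anti-aldol of step 9 with 15, with one further equivalent of TMSCl and Et3N so that the acid travels as its silyl ester, gives the aldol imide acid F11. MeOMgBr as in step 10 then returns the sequence to the route at 19.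

Further compounds
F1 | step 13 | methyl 2-(dimethoxymethyl)-5-[(2R)-2-methyl-2-(triethylsilyloxy)but-3-en-1-yl]furan-3-carboxylate | C=C[C@](C)(O[Si](CC)(CC)CC)Cc1cc(C(=O)OC)c(C(OC)OC)o1
F2 | step 13 | hydroformylation aldehyde of F1 | O=CCC[C@](C)(O[Si](CC)(CC)CC)Cc1cc(C(=O)OC)c(C(OC)OC)o1
F3 | step 13 | 2-formyl-1,3-dithiane derived from F2 | O=CC1(SCCCS1)C[C@](C)(O[Si](CC)(CC)CC)Cc1cc(C(=O)OC)c(C(OC)OC)o1
F4 | step 13 | anti-aldol imide of F3 with 15 | OC/C(C)=C/CC[C@H](C(=O)N1[C@H](Cc2ccccc2)COC1=O)[C@@H](O)C1(SCCCS1)C[C@](C)(O[Si](CC)(CC)CC)Cc1cc(C(=O)OC)c(C(OC)OC)o1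
F5 | step 13 | C20 methyl ester of F4 | OC/C(C)=C/CC[C@H](C(=O)OC)[C@@H](O)C1(SCCCS1)C[C@](C)(O[Si](CC)(CC)CC)Cc1cc(C(=O)OC)c(C(OC)OC)o1
F6 | step 13 | triol furfural (acetal and silyl ether removed) | OC/C(C)=C/CC[C@H](C(=O)OC)[C@@H](O)C1(SCCCS1)C[C@](C)(O)Cc1cc(C(=O)OC)c(C=O)o1
F7 | step 13 | E-allylic bromide of F6 | BrC/C(C)=C/CC[C@H](C(=O)OC)[C@@H](O)C1(SCCCS1)C[C@](C)(O)Cc1cc(C(=O)OC)c(C=O)o1
F8 | step 13 | macrocyclic C2 carbinol (2-hydroxy derivative of 27, carbinol configuration not defined) | C=C(C)[C@@H]1CC[C@H](C(=O)OC)[C@@H](O)C3(SCCCS3)C[C@](C)(O)CC2=CC(C(=O)OC)=C(C1O)O2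
F9 | step 13 | C2 O-thiocarbonylimidazolide of F8 | C=C(C)[C@@H]1CC[C@H](C(=O)OC)[C@@H](O)C3(SCCCS3)C[C@](C)(O)CC2=CC(C(=O)OC)=C(C1OC(=S)n1ccnc1)O2
F0 | step 9 | none | none
F10 | step 11 | formyl dithiane acid (CH2CO2H analogue of 9) | O=CC1(SCCCS1)C[C@](C)(O[Si](CC)(CC)CC)Cc1cc(C(=O)OC)c(CC(=O)O)o1
F11 | step 11 | aldol imide acid (CH2CO2H analogue of 17) | OC/C(C)=C/CC[C@H](C(=O)N1[C@H](Cc2ccccc2)COC1=O)[C@@H](O)C1(SCCCS1)C[C@](C)(O[Si](CC)(CC)CC)Cc1cc(C(=O)OC)c(CC(=O)O)o1
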